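**Plan**
- **Cuts (retrosynthesis):** (i) C8–Cl, back to the 7,8-β-epoxide. (ii) C5–C6, the cis-diol bond of ring A, back to a 1,6-dialdehyde (reductive carbonyl coupling). (iii) O1–C2 and C4–C4a of the pyranone (ring B), back to an ynoyl chloride and a β-keto thioester. (iv) C4a–C8a (Claisen) and ArCH2–CH2 (alkylation).
- **Enabling feature:** C5 and C6 are both carbinol carbons, a vicinal cis-diol. C5 sits on C4a of ring B, peri to the C4 carbonyl, so its aldehyde is a conjugated, chelating and easily reduced ketyl precursor. C6–C7–C8–C8a are the four carbons of L-tartaric acid.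
- **Forward order:** the side-chain ynoic acid and the tartrate-derived β-keto thioester are joined and ring B forms first. Both thioesters are then reduced to aldehydes, ring A closes, the epoxide is made, and HCl opens it.
- **Stereochemistry:** C7 and C8 come from L-tartrate and are carried as a trans-dioxolane, a temporary ring. C5 and C6 arise in the ring closure, controlled by that ring and by samarium chelation. C8 goes O → epoxide → Cl by two inversions, so its configuration is retained overall.

Key step: step 8

Remark: the SMILES reads as (5S,6S,7S,8R), that is O5, O6 and O7 on one face of ring A (called β) and Cl on the other (α). Chromone numbering is used throughout, also for open-chain precursors. Ar = 4-methoxy-3-(methoxymethoxy)phenyl.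

**Step 1**
Reactants: 1 3-hydroxy-4-methoxybenzyl alcohol
Product: 2 [4-methoxy-3-(methoxymethoxy)phenyl]methanol
Conditions: MOMCl (1.1 equiv), K2CO3, acetone, 0 °C to rt
Reagents that add atoms: chloromethyl methyl ether (MOMCl), COCCl
Why: Williamson-type O-alkylation in which K2CO3 deprotonates only the phenol, giving an acetal that survives base, SmI2 and weak acid and falls in the last step.

**Step 2**
Reactants: 2 [4-methoxy-3-(methoxymethoxy)phenyl]methanol
Product: 3 4-(bromomethyl)-1-methoxy-2-(methoxymethoxy)benzene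
Conditions: CBr4, PPh3, CH2Cl2, 0 °C; used at once
Reagents that add atoms: tetrabromomethane, BrC(Br)(Br)Br
Why: The Appel reaction converts the primary benzylic alcohol to the bromide under neutral conditions that spare the MOM acetal.

**Step 3**
Reactants: 3 4-(bromomethyl)-1-methoxy-2-(methoxymethoxy)benzene; 4 but-2-ynoic acid
Product: 5 5-Ar-pent-2-ynoic acid
Conditions: 4, LiN(iPr)2 (2.2 equiv), THF–DMPU, −78 to −20 °C; then 3, −78 °C to rt; cold 1 M HCl work-up
Reagents that add atoms: none
Why: Alkylation of the dianion of but-2-ynoic acid at its γ-carbon, a known route to 4-substituted 2-alkynoic acids, forms the ArCH2–CH2 bond with a reactive benzylic bromide.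

**Step 4**
Reactants: 6 dimethyl (4R,5R)-2,2-dimethyl-1,3-dioxolane-4,5-dicarboxylate (dimethyl 2,3-O-isopropylidene-L-tartrate)
Product: 7 S,S'-diethyl (4R,5R)-2,2-dimethyl-1,3-dioxolane-4,5-dicarbothioate
Conditions: AlMe3, EtSH (2.5 equiv each), CH2Cl2, 0 °C to rt; aq. HCl work-up
Reagents that add atoms: ethanethiol, CCS
Why: Ester-to-thioester exchange with the aluminium thiolate Me2AlSEt leaves the stereocentres untouched, and the trans-dioxolane is in any case the more stable epimer.

**Step 5**
Reactants: 7 S,S'-diethyl (4R,5R)-2,2-dimethyl-1,3-dioxolane-4,5-dicarbothioate; 8 S-ethyl ethanethioate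
Product: 9 S-ethyl (4R,5R)-5-[3-(ethylsulfanyl)-3-oxopropanoyl]-2,2-dimethyl-1,3-dioxolane-4-carbothioate
Conditions: 8 (2 equiv), LiN(SiMe3)2 (2 equiv), THF, −78 °C; added to 7 (slight excess) in THF, −78 °C; aq. NH4Cl
Reagents that add atoms: none
Why: In this crossed Claisen condensation of a thioacetate enolate with a thioester the first product is deprotonated at once, its charge slows a second attack (as in the mono-saponification of tartrate diesters), and Dieckmann closure is blocked because it would give a trans-fused bicyclo[3.3.0] system.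

**Step 6**
Reactants: 5 5-Ar-pent-2-ynoic acid; 9 S-ethyl (4R,5R)-5-[3-(ethylsulfanyl)-3-oxopropanoyl]-2,2-dimethyl-1,3-dioxolane-4-carbothioate
Product: 12 S-ethyl 2-[(4R,5R)-5-(ethylsulfanylcarbonyl)-2,2-dimethyl-1,3-dioxolan-4-yl]-6-(2-Ar-ethyl)-4-oxo-4H-pyran-3-carbothioate, via acid chloride 10 (not isolated), via triacylmethane enol 11 (not isolated)
Conditions: 5, 1-chloro-N,N,2-trimethylprop-1-en-1-amine, CH2Cl2, 0 °C; then 9, MgCl2, pyridine, CH2Cl2, 0 °C to rt; then Et3N (cat.), rt
Reagents that add atoms: 1-chloro-N,N,2-trimethylprop-1-en-1-amine, CC(C)=C(Cl)N(C)C (the chlorine of 10 only)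
Why: C-acylation of the magnesium chelate of a β-dicarbonyl compound by an acid chloride, then 6-endo-dig oxa-Michael addition of the C8a enol oxygen to the ynone (the known path from acetylenic β-diketones to 4-pyranones), places the C5 thioester carbon on C4a without regiochemical ambiguity.

**Step 7**
Reactants: 12 pyranone bis-thioester
Product: 13 2-[(4R,5R)-5-formyl-2,2-dimethyl-1,3-dioxolan-4-yl]-6-(2-Ar-ethyl)-4-oxo-4H-pyran-3-carbaldehyde
Conditions: Et3SiH (6 equiv), Pd/C, acetone, rt; filtered and used at once
Reagents that add atoms: none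
Why: In the Fukuyama reduction zerovalent palladium inserts into each acyl–S bond and the silane delivers hydride, stopping at the aldehyde under neutral conditions that leave the pyranone, ketal and MOM ether alone.

**Step 8**
Reactants: 13 dialdehyde
Product: 14 (5S,6S,7S,8R)-5,6-dihydroxy-7,8-(isopropylidenedioxy)-2-(2-Ar-ethyl)-5,6,7,8-tetrahydro-4H-chromen-4-one
Conditions: SmI2 (0.1 M in THF, 2.5 equiv, slow addition), THF (0.005 M in 13), −78 to −20 °C, no proton source; then sat. aq. NaHCO3
Reagents that add atoms: none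
Why: This is an intramolecular SmI2 pinacol coupling of a 1,6-dialdehyde, the reaction type known for closing sugar-derived dialdehydes to cis-cyclohexane-1,2-diols: divalent samarium first reduces the C5 formyl group, the better acceptor because it is conjugated with C4a=C8a and the C4 carbonyl, the trivalent samarium ketyl adds to the metal-activated C6 aldehyde, and a second electron transfer gives the diolate that is protonated on work-up. Ring A closes in the 6-exo-trig mode, with the C6=O oxygen outside the new ring. At C5 the six-membered O4–Sm–O5 chelate holds O5 in the pyranone plane on the C4=O side, so it ends pseudo-equatorial, and samarium bridging of O5 and O6 makes the new diol cis. At C6 the trans-fused dioxolane locks O7 and O8 diequatorial, which sets the C7–O7 bond antiperiplanar to the forming bond (polar Felkin–Anh arrangement) and sends O6 axial, cis to O7, so that 7S relays to 6S and 5S. The ketyl must cyclise faster than it accepts a second electron, which would expel O8 from C8 as from a vinylogous α-alkoxy ketone; a ketal oxygen (poor leaving group) in place of the final chlorine, slow addition of the reductant, low temperature and the absence of a proton source secure this. High dilution suppresses intermolecular coupling, and epimerisation at C7 or C8 is harmless because the trans-dioxolane is the stable isomer.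

**Step 9**
Reactants: 14 5β,6β-diol 7β,8α-acetonide
Product: 15 5β,6β:7β,8α-bis(isopropylidenedioxy)-2-(2-Ar-ethyl)-5,6,7,8-tetrahydro-4H-chromen-4-one
Conditions: Me2C(OMe)2, PPTS (cat.), CH2Cl2, rt
Reagents that add atoms: 2,2-dimethoxypropane, COC(C)(C)OC
Why: In this acid-catalysed transketalisation only the cis-5,6-diol is free, so it is capped as a cis-fused dioxolane.

**Step 10**
Reactants: 15 bis-acetonide
Product: 16 7β,8α-dihydroxy-5β,6β-(isopropylidenedioxy)-2-(2-Ar-ethyl)-5,6,7,8-tetrahydro-4H-chromen-4-one
Conditions: AcOH–H2O (4:1), 0 °C to rt, stopped at mono-cleavage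
Reagents that add atoms: none
Why: Under kinetic ketal hydrolysis the strained trans-fused dioxolane on a six-membered ring cleaves much faster than the cis-fused one, the selectivity familiar from inositol diketals.

**Step 11**
Reactants: 16 7β,8α-diol 5β,6β-acetonide
Product: 18 7β,8β-epoxy-5β,6β-(isopropylidenedioxy)-2-(2-Ar-ethyl)-5,6,7,8-tetrahydro-4H-chromen-4-one, via 8-O-nosylate 17 (not isolated)
Conditions: 4-O2NC6H4SO2Cl (1.05 equiv), Et3N, CH2Cl2, −20 to 0 °C; then DBU, 0 °C to rt
Reagents that add atoms: 4-nitrobenzenesulfonyl chloride, O=S(=O)(Cl)c1ccc(cc1)[N+](=O)[O-] (in 17 only)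
Why: Sulfonylation should select the more acidic and less hindered hydroxyl next to an acceptor (C8–OH is the vinylogous counterpart of the α-hydroxyl of a 2,3-dihydroxy ester), and intramolecular Williamson (SN2) closure by O7 then inverts C8 to give the β-epoxide.

**Step 12**
Reactants: 18 7β,8β-epoxide
Product: 20 (5S,6S,7S,8R)-8-chloro-5,6,7-trihydroxy-2-[2-(3-hydroxy-4-methoxyphenyl)ethyl]-5,6,7,8-tetrahydro-4H-chromen-4-one, via chlorohydrin acetonide 19 (not isolated)
Conditions: HCl (4 M in 1,4-dioxane), CH2Cl2, −20 to 0 °C; then H2O–THF, rt to 40 °C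
Reagents that add atoms: hydrogen chloride, Cl
Why: Acid-promoted SN2 opening of the epoxide by chloride at C8 (activated by the adjacent pyranone π system, whereas C7 is retarded by the β-oxygen at C6) inverts C8 to the trans-chlorohydrin, as in the presumed biogenesis of the chlorinated tetrahydrochromones, and aqueous acid then hydrolyses the ketal and the MOM acetal.

**Compound list**
1 | 3-hydroxy-4-methoxybenzyl alcohol | COc1ccc(CO)cc1O | starting material
2 | [4-methoxy-3-(methoxymethoxy)phenyl]methanol | COCOc1cc(CO)ccc1OC | intermediate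
3 | 4-(bromomethyl)-1-methoxy-2-(methoxymethoxy)benzene | COCOc1cc(CBr)ccc1OC | intermediate
4 | but-2-ynoic acid | CC#CC(=O)O | starting material
5 | 5-[4-methoxy-3-(methoxymethoxy)phenyl]pent-2-ynoic acid | COCOc1cc(CCC#CC(=O)O)ccc1OC | intermediate
6 | dimethyl (4R,5R)-2,2-dimethyl-1,3-dioxolane-4,5-dicarboxylate | COC(=O)[C@@H]1OC(C)(C)O[C@H]1C(=O)OC | starting material
7 | S,S'-diethyl (4R,5R)-2,2-dimethyl-1,3-dioxolane-4,5-dicarbothioate | CCSC(=O)[C@@H]1OC(C)(C)O[C@H]1C(=O)SCC | intermediate
8 | S-ethyl ethanethioate | CCSC(C)=O | starting material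
9 | S-ethyl (4R,5R)-5-[3-(ethylsulfanyl)-3-oxopropanoyl]-2,2-dimethyl-1,3-dioxolane-4-carbothioate | CCSC(=O)CC(=O)[C@@H]1OC(C)(C)O[C@H]1C(=O)SCC | intermediate
10 | 5-[4-methoxy-3-(methoxymethoxy)phenyl]pent-2-ynoyl chloride (not isolated) | COCOc1cc(CCC#CC(=O)Cl)ccc1OC | intermediate
11 | triacylmethane from C-acylation of 9 at C4a, drawn as its C8a enol (not isolated) | CCSC(=O)C(C(=O)C#CCCc1ccc(OC)c(OCOC)c1)=C(O)[C@@H]2OC(C)(C)O[C@H]2C(=O)SCC | intermediate
12 | pyranone bis-thioester (C5 and C6 as C(O)SEt, trans-dioxolane on C7/C8) | COCOc1cc(CCc2cc(=O)c(C(=O)SCC)c(o2)[C@@H]3OC(C)(C)O[C@H]3C(=O)SCC)ccc1OC | intermediate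
13 | pyranone dialdehyde (C5 and C6 as CHO) | COCOc1cc(CCc2cc(=O)c(C=O)c(o2)[C@@H]3OC(C)(C)O[C@H]3C=O)ccc1OC | intermediate
14 | (5S,6S,7S,8R)-5,6-diol 7,8-acetonide | COCOc1cc(CCc2cc(=O)c3c(o2)[C@@H]4OC(C)(C)O[C@H]4[C@@H](O)[C@H]3O)ccc1OC | intermediate
15 | 5β,6β:7β,8α-bis-acetonide | COCOc1cc(CCc2cc(=O)c3c(o2)[C@@H]4OC(C)(C)O[C@H]4[C@H]5OC(C)(C)O[C@@H]35)ccc1OC | intermediate
16 | 7β,8α-diol 5β,6β-acetonide | COCOc1cc(CCc2cc(=O)c3c(o2)[C@H](O)[C@@H](O)[C@H]4OC(C)(C)O[C@@H]34)ccc1OC | intermediate
17 | 8α-(4-nitrobenzenesulfonyloxy)-7β-ol 5β,6β-acetonide (not isolated) | COCOc1cc(CCc2cc(=O)c3c(o2)[C@H](OS(=O)(=O)c4ccc(cc4)[N+](=O)[O-])[C@@H](O)[C@H]5OC(C)(C)O[C@@H]35)ccc1OC | intermediate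
18 | 7β,8β-epoxide 5β,6β-acetonide | COCOc1cc(CCc2cc(=O)c3c(o2)[C@H]4O[C@H]4[C@H]5OC(C)(C)O[C@@H]35)ccc1OC | intermediate
19 | 8α-chloro-7β-ol 5β,6β-acetonide MOM ether (not isolated) | COCOc1cc(CCc2cc(=O)c3c(o2)[C@H](Cl)[C@@H](O)[C@H]4OC(C)(C)O[C@@H]34)ccc1OC | intermediate
20 | (5S,6S,7S,8R)-8-chloro-5,6,7-trihydroxy-2-[2-(3-hydroxy-4-methoxyphenyl)ethyl]-5,6,7,8-tetrahydro-4H-chromen-4-one | COc1ccc(CCc2cc(=O)c3c(o2)[C@H](Cl)[C@@H](O)[C@@H](O)[C@H]3O)cc1O | target

Total step count: 12.
Longest linear sequence: 10 steps (1 → 2 → 3 → 5 → 12 → 13 → 14 → 15 → 16 → 18 → 20, that is steps 1–3 and 6–12).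

**Steps most likely to fail**

**1. Step 8.**
- Possible failures: poor facial selectivity (attack on the other face of the C6 aldehyde, or O5 ending pseudo-axial); reductive expulsion of O8 after a second electron transfer; or slow closure against the strain of the trans-fused dioxolane, so that simple reduction or intermolecular coupling takes over.
- Fallback: olefin metathesis plus directed dihydroxylation, with no ketyl chemistry. It sets out from 13 and returns at 15.
- Double Wittig methylenation (Ph3P=CH2, THF, −78 to 0 °C) should give the divinyl ketal F1.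
- Aqueous acetic acid at 50 °C should free the open-chain threo-diol, the divinyl diol F2.
- Ring-closing metathesis with the second-generation Hoveyda–Grubbs catalyst in CH2Cl2 should close ring A under neutral conditions to the trans-7,8-dihydroxy-7,8-dihydrochromone F3.
- Stoichiometric OsO4 with TMEDA (CH2Cl2, −78 °C), hydrogen-bonded to the allylic 7-OH, should add to the β face of C5=C6. After cleavage of the osmate with aq. Na2SO3 this should give the 5β,6β,7β,8α-tetrol F4.
- Exhaustive ketalisation (2-methoxypropene, PPTS) then rejoins the route at 15.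

**2. Step 11.**
- Possible failures: loss of regiocontrol (sulfonylation at O7 or at both hydroxyls, which would lead to the α-epoxide); displacement of the reactive C8 sulfonate by chloride ion; or base-induced elimination.
- Fallback: both oxygens are activated alike and the regiochemistry is left to the more SN2-reactive carbon. It sets out from 16 and returns at 19.
- 1,1'-Sulfonyldiimidazole with NaH in THF should give the trans-fused 7,8-cyclic sulfate F5.
- LiBr should open it at C8 with inversion. Hydrolysis of the sulfate monoester (cat. H2SO4, one equivalent of H2O, THF) should then give the 8β-bromo-7β-ol F6.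
- LiCl in DMF should displace bromide with a second inversion to give 19, which is then hydrolysed as in the second stage of step 12.

**3. Step 5.**
- Possible failures: a second Claisen attack on the remaining thioester, or base-induced β-elimination that opens the dioxolane.
- Fallback: desymmetrisation by mono-hydrolysis, then a neutral decarboxylative Claisen condensation. It sets out from 7 and returns at 9.
- LiOH (1 equiv, THF–H2O, 0 °C) should give the acid thioester F7.
- 1,1'-Carbonyldiimidazole in THF should give the acyl imidazolide F8.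
- The magnesium salt of 3-(ethylsulfanyl)-3-oxopropanoic acid (formed with iPrMgCl, THF, rt) should acylate at the imidazolide only and decarboxylate to 9.

**Further compounds**
F1 | step 8 | 2-[(4R,5S)-2,2-dimethyl-5-vinyl-1,3-dioxolan-4-yl]-3-vinyl-6-(2-Ar-ethyl)-4H-pyran-4-one | COCOc1cc(CCc2cc(=O)c(C=C)c(o2)[C@@H]3OC(C)(C)O[C@H]3C=C)ccc1OC
F2 | step 8 | divinyl threo-diol (ketal of F1 removed) | COCOc1cc(CCc2cc(=O)c(C=C)c(o2)[C@H](O)[C@@H](O)C=C)ccc1OC
F3 | step 8 | 7β,8α-dihydroxy-2-(2-Ar-ethyl)-7,8-dihydro-4H-chromen-4-one | COCOc1cc(CCc2cc(=O)c3c(o2)[C@H](O)[C@@H](O)C=C3)ccc1OC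
F4 | step 8 | 5β,6β,7β,8α-tetrahydroxy-2-(2-Ar-ethyl)-5,6,7,8-tetrahydro-4H-chromen-4-one | COCOc1cc(CCc2cc(=O)c3c(o2)[C@H](O)[C@@H](O)[C@@H](O)[C@H]3O)ccc1OC
F5 | step 11 | 7β,8α-cyclic sulfate 5β,6β-acetonide | COCOc1cc(CCc2cc(=O)c3c(o2)[C@@H]4OS(=O)(=O)O[C@H]4[C@H]5OC(C)(C)O[C@@H]35)ccc1OC
F6 | step 11 | 8β-bromo-7β-ol 5β,6β-acetonide | COCOc1cc(CCc2cc(=O)c3c(o2)[C@@H](Br)[C@@H](O)[C@H]4OC(C)(C)O[C@@H]34)ccc1OC
F7 | step 5 | (4R,5R)-5-(ethylsulfanylcarbonyl)-2,2-dimethyl-1,3-dioxolane-4-carboxylic acid | OC(=O)[C@@H]1OC(C)(C)O[C@H]1C(=O)SCC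
F8 | step 5 | S-ethyl (4R,5R)-5-(imidazole-1-carbonyl)-2,2-dimethyl-1,3-dioxolane-4-carbothioate | O=C(n1ccnc1)[C@@H]2OC(C)(C)O[C@H]2C(=O)SCC
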